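**Plan**

- Retrosynthesis: the lactone O2–C3 bond is cut first (a benzylic C–H becomes C–O). Next come C3–C1′ (toluic acid dianion + primary iodide), the spiro C5″–O6″ bond (hydroxy enol ether), O1″–C5″ (alkynol) and C3″–C4″ (acetylide + epoxide).
- Forward: two epoxides and a propargyl unit give the alkynol. Ring A closes by Pd(II) 5-endo cyclization and ring B by acid-catalysed spiroacetalization. The chain is then joined to the arene by lateral alkylation, and the lactone ring is closed last.
- Stereochemistry: C2″ from a kinetically resolved epoxide; C7″ from (S)-propylene oxide; C5″ from a catalyst-controlled kinetic spiroacetalization (attack anti to the C2″ chain); C3 from the chiral copper catalyst of the key step.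
- Enabling feature: in the 2-benzofuran-1(3H)-one ring the carboxyl carbon C1 (on C7a) and C3 (on C3a) are ortho, so a carboxyl oxygen and a C3–H are 1,5-related. An aroyloxy radical at C1 removes exactly that hydrogen, and the same carboxyl then closes the five-membered lactone; the OMe at C7 blocks the other ortho site.
- Precursor design: the plain 2-alkylbenzoic acid, activated as its N-acyloxyphthalimide. The N–O bond is the built-in oxidant and leaves as phthalimide in the ring closure.

Key step: step 9

Assumption: the sense of induction of the chiral acid (step 5) and of the bisoxazoline (step 9) cannot be derived safely for these substrates; for the acid, the antipode that gives 9 in a first run would be used. For the bisoxazoline, whichever antipode delivers the (3R)-lactone in a first run is taken.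

Step 1
Reactants: 1 (±)-2-(hex-5-en-1-yl)oxirane
Product: 2 (S)-2-(hex-5-en-1-yl)oxirane
Conditions: (S,S)-(salen)Co(III)OAc (0.5 mol %), H2O (0.55 equiv), neat, 0 °C → rt; distillation
Reagents that add atoms: none
Why: Hydrolytic kinetic resolution of a terminal epoxide, in which the (S,S)-cobalt catalyst should hydrolyse the (R)-epoxide to the diol and leave the (S)-epoxide that later becomes C2″.

Step 2
Reactants: 3 (S)-2-methyloxirane
Product: 5 (S)-tert-butyl(hex-5-yn-2-yloxy)dimethylsilane, via (S)-hex-5-yn-2-ol 4 (not isolated)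
Conditions: HC≡CCH2Br, Mg, HgCl2 (cat.), Et2O, 0 °C; 3, −20 → 0 °C; H2O work-up; crude + TBSCl, imidazole, DMF, rt
Reagents that add atoms: propargylmagnesium bromide (C#CC[Mg]Br); tert-butyldimethylsilyl chloride (CC(C)(C)[Si](C)(C)Cl)
Why: Propargyl/allenyl Grignard opening of the epoxide at its CH2 does not touch the C–O stereocentre, so 3 delivers C7″ in the required configuration, and the volatile alcohol is silylated crude to mask it during the acetylide step.

Step 3
Reactants: 5 (S)-tert-butyl(hex-5-yn-2-yloxy)dimethylsilane; 2 (S)-2-(hex-5-en-1-yl)oxirane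
Product: 6 (7S,13S)-13-[(tert-butyldimethylsilyl)oxy]tetradec-1-en-9-yn-7-ol
Conditions: 5 (1.2 equiv), n-BuLi, THF, −78 °C; BF3·OEt2; 2, −78 °C
Reagents that add atoms: none
Why: BF3-promoted opening of a terminal epoxide by a lithium acetylide (Yamaguchi alkynylation) occurs at the CH2 terminus with retention at the carbinol carbon and tolerates the silyl ether and the terminal alkene.

Step 4
Reactants: 6 (7S,13S)-13-[(tert-butyldimethylsilyl)oxy]tetradec-1-en-9-yn-7-ol
Product: 8 (2S)-4-[(5S)-5-(hex-5-en-1-yl)-4,5-dihydrofuran-2-yl]butan-2-ol, via silyl ether dihydrofuran 7 (not isolated)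
Conditions: PdCl2(PhCN)2 (3 mol %), Et2O, rt; then Et3N, TBAF, THF, rt; basic alumina
Reagents that add atoms: none
Why: Pd(II)-catalysed 5-endo-dig hydroalkoxylation of a homopropargylic alcohol gives the 2,3-dihydrofuran (ring A, no new stereocentre), and fluoride then frees the secondary alcohol under basic conditions that the enol ether survives.

Step 5
Reactants: 8 (2S)-4-[(5S)-5-(hex-5-en-1-yl)-4,5-dihydrofuran-2-yl]butan-2-ol
Product: 9 (2S,5R,7S)-2-(hex-5-en-1-yl)-7-methyl-1,6-dioxaspiro[4.4]nonane
Conditions: confined chiral imidodiphosphoric acid (from two 3,3′-bis(2,4,6-triethylphenyl)-BINOL units, 5 mol %), MTBE, 4 Å MS, −25 °C; Et3N quench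
Reagents that add atoms: none
Why: Catalytic asymmetric spiroacetalization of an ω-hydroxy cyclic enol ether by a confined Brønsted acid, in which protonation at C3 of the dihydrofuran gives the oxocarbenium ion and the hydroxyl closes ring B (5-exo-trig) under kinetic control, the chiral counter-anion together with the intrinsic preference for attack anti to the C2″ chain setting C5″ as R (O6″ trans to the chain), a centre that thermodynamics would not bias.

Step 6
Reactants: 9 (2S,5R,7S)-2-(hex-5-en-1-yl)-7-methyl-1,6-dioxaspiro[4.4]nonane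
Product: 11 (2S,5R,7S)-2-(6-iodohexyl)-7-methyl-1,6-dioxaspiro[4.4]nonane, via alkylzirconocene chloride 10 (not isolated)
Conditions: Cp2Zr(H)Cl, THF, rt; then I2, 0 °C; aq. Na2S2O3/NaHCO3
Reagents that add atoms: iodine (II)
Why: Hydrozirconation of the terminal alkene with the Schwartz reagent places zirconium on the terminal carbon, and iodinolysis of the C–Zr bond gives the primary iodide under non-acidic conditions that should leave the spiro centre untouched.

Step 7
Reactants: 12 2,4-dimethoxy-6-methylbenzoic acid; 11 (2S,5R,7S)-2-(6-iodohexyl)-7-methyl-1,6-dioxaspiro[4.4]nonane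
Product: 13 2,4-dimethoxy-6-{7-[(2S,5R,7S)-7-methyl-1,6-dioxaspiro[4.4]nonan-2-yl]heptyl}benzoic acid
Conditions: 12 (2 equiv), LDA (4.0 equiv, commercial solution), THF, −78 → 0 °C; 11 (1 equiv), −78 → 0 °C; pH 4 phosphate buffer, 0 °C
Reagents that add atoms: none
Why: Lateral (benzylic) lithiation of an o-toluic acid to its dianion followed by SN2 alkylation with a primary iodide forms the C3–C1′ bond and gives the free acid directly, the buffered work-up avoiding acid that could equilibrate C5″.

Step 8
Reactants: 13 2,4-dimethoxy-6-{7-[(2S,5R,7S)-7-methyl-1,6-dioxaspiro[4.4]nonan-2-yl]heptyl}benzoic acid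
Product: 14 1,3-dioxoisoindolin-2-yl 2,4-dimethoxy-6-{7-[(2S,5R,7S)-7-methyl-1,6-dioxaspiro[4.4]nonan-2-yl]heptyl}benzoate
Conditions: N-hydroxyphthalimide, DIC, DMAP (10 mol %), CH2Cl2, 0 °C → rt
Reagents that add atoms: N-hydroxyphthalimide (O=C1c2ccccc2C(=O)N1O)
Why: Carbodiimide/DMAP (Steglich-type) esterification with N-hydroxyphthalimide installs the redox-active N–O bond that serves as the built-in oxidant of the key step.

Step 9
Reactants: 14 1,3-dioxoisoindolin-2-yl 2,4-dimethoxy-6-{7-[(2S,5R,7S)-7-methyl-1,6-dioxaspiro[4.4]nonan-2-yl]heptyl}benzoate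
Product: 15 (3R)-5,7-dimethoxy-3-{6-[(2S,5R,7S)-7-methyl-1,6-dioxaspiro[4.4]nonan-2-yl]hexyl}-2-benzofuran-1(3H)-one
Conditions: fac-Ir(ppy)3 (1 mol %), Cu(MeCN)4PF6 (10 mol %), chiral t-Bu-bis(oxazoline) (12 mol %, enantiomer chosen for the 3R configuration of 15), MeCN–PhCF3 (1:1), 450 nm LEDs, 0 °C, Ar
Reagents that add atoms: none
Why: Proposed new method: excited Ir(ppy)3 should reduce the N-acyloxyphthalimide, whose N–O bond breaks to an aroyloxy radical and phthalimide anion; the oxygen radical abstracts a hydrogen from the ortho benzylic CH2 through a six-membered transition state (1,5-HAT), the secondary benzylic radical is captured by the bisoxazoline-ligated Cu(II) carboxylate (formed from Cu(I) and Ir(IV)), and C–O reductive elimination from the chelated Cu(III) gives the lactone and Cu(I), with phthalimide as the only by-product. The closest known reaction types are the racemic persulfate/copper lactonization of 2-alkylbenzoic acids through aroyloxy radicals, the enantioselective Cu/bisoxazoline cyanation of benzylic radicals generated from N-acyloxyphthalimides under photoredox conditions or by N-radical 1,5-HAT, and the enantioselective Cu/bisoxazoline coupling of benzylic radicals with a tethered carboxylate in alkene oxy-functionalization. The γ-lactone closes by bonding of the carboxylate oxygen to the benzylic carbon within a six-membered cupracycle, formally a 5-exo-tet closure onto the ring-fused position. C3 is the only new stereocentre and is set by the chiral ligand in the radical capture and reductive elimination, since the spiroketal stereocentres are at least seven bonds away and without influence, so the ligand antipode decides between 3R and 3S. The step needs site selectivity, secured by the 1,5-relationship because only the C3 hydrogens are within reach of the carboxyl oxygen while the other ortho position carries OMe, and it needs C–O coupling to beat C–N coupling and decarboxylation, which chelation of the carboxylate to copper and the fast intramolecular hydrogen transfer should secure. No acid stronger than phthalimide is formed and the oxidant is present as exactly one equivalent in the substrate, so the spiro centre should not equilibrate and the product cannot be oxidised further.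

**Compound list**

1 | (±)-2-(hex-5-en-1-yl)oxirane (racemic 1,2-epoxyoct-7-ene) | C=CCCCCC1CO1 | starting material
2 | (S)-2-(hex-5-en-1-yl)oxirane | C=CCCCC[C@H]1CO1 | intermediate
3 | (S)-2-methyloxirane ((S)-propylene oxide) | C[C@H]1CO1 | starting material
4 | (S)-hex-5-yn-2-ol | C[C@H](O)CCC#C | intermediate (not isolated)
5 | (S)-tert-butyl(hex-5-yn-2-yloxy)dimethylsilane | C[C@H](O[Si](C)(C)C(C)(C)C)CCC#C | intermediate
6 | (7S,13S)-13-[(tert-butyldimethylsilyl)oxy]tetradec-1-en-9-yn-7-ol | C[C@H](O[Si](C)(C)C(C)(C)C)CCC#CC[C@@H](O)CCCCC=C | intermediate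
7 | tert-butyl{[(2S)-4-[(5S)-5-(hex-5-en-1-yl)-4,5-dihydrofuran-2-yl]butan-2-yl]oxy}dimethylsilane | C[C@H](O[Si](C)(C)C(C)(C)C)CCC1=CC[C@H](CCCCC=C)O1 | intermediate (not isolated)
8 | (2S)-4-[(5S)-5-(hex-5-en-1-yl)-4,5-dihydrofuran-2-yl]butan-2-ol | C[C@H](O)CCC1=CC[C@H](CCCCC=C)O1 | intermediate
9 | (2S,5R,7S)-2-(hex-5-en-1-yl)-7-methyl-1,6-dioxaspiro[4.4]nonane | C=CCCCC[C@H]1CC[C@@]2(CC[C@H](C)O2)O1 | intermediate
10 | chlorobis(cyclopentadienyl){6-[(2S,5R,7S)-7-methyl-1,6-dioxaspiro[4.4]nonan-2-yl]hexyl}zirconium (Cp rings drawn σ-bonded) | Cl[Zr](CCCCCC[C@H]1CC[C@@]2(CC[C@H](C)O2)O1)(C1C=CC=C1)C1C=CC=C1 | intermediate (not isolated)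
11 | (2S,5R,7S)-2-(6-iodohexyl)-7-methyl-1,6-dioxaspiro[4.4]nonane | ICCCCCC[C@H]1CC[C@@]2(CC[C@H](C)O2)O1 | intermediate
12 | 2,4-dimethoxy-6-methylbenzoic acid | COc1cc(C)c(C(=O)O)c(OC)c1 | starting material
13 | 2,4-dimethoxy-6-{7-[(2S,5R,7S)-7-methyl-1,6-dioxaspiro[4.4]nonan-2-yl]heptyl}benzoic acid | COc1cc(CCCCCCC[C@H]2CC[C@@]3(CC[C@H](C)O3)O2)c(C(=O)O)c(OC)c1 | intermediate
14 | 1,3-dioxoisoindolin-2-yl 2,4-dimethoxy-6-{7-[(2S,5R,7S)-7-methyl-1,6-dioxaspiro[4.4]nonan-2-yl]heptyl}benzoate | COc1cc(CCCCCCC[C@H]2CC[C@@]3(CC[C@H](C)O3)O2)c(C(=O)ON4C(=O)c5ccccc5C4=O)c(OC)c1 | intermediate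
15 | (3R)-5,7-dimethoxy-3-{6-[(2S,5R,7S)-7-methyl-1,6-dioxaspiro[4.4]nonan-2-yl]hexyl}-2-benzofuran-1(3H)-one | COc1cc(OC)c2c(c1)[C@@H](CCCCCC[C@H]1CC[C@@]3(CC[C@H](C)O3)O1)OC2=O | target

**Totals**

Total step count: 9. Longest linear sequence: 8 steps (3 → 15 through steps 2–9; the branch from 1 is equally long, steps 1 and 3–9).

**Steps most likely to fail**

1. Step 9 (Proposed new method). What may go wrong:
   - decarboxylation or intermolecular hydrogen abstraction by the aroyloxy radical before the 1,5-shift;
   - C–N coupling of the benzylic radical with copper-bound phthalimide;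
   - poor facial selectivity in the copper step, or outer-sphere oxidation to the benzylic cation followed by non-selective lactonization;
   - Lewis-acid equilibration of the spiro centre.

   Fallback with known chemistry, setting out from 11 and coming back at 15. Iodine–lithium exchange on 11 (t-BuLi, Et2O, −78 °C) and addition to commercial 3,5-dimethoxybenzaldehyde would give the epimeric alcohols 1-(3,5-dimethoxyphenyl)-7-[(2S,5R,7S)-7-methyl-1,6-dioxaspiro[4.4]nonan-2-yl]heptan-1-ol F1. Dess–Martin oxidation buffered with NaHCO3 would give the ketone 1-(3,5-dimethoxyphenyl)-7-[(2S,5R,7S)-7-methyl-1,6-dioxaspiro[4.4]nonan-2-yl]heptan-1-one F2. Corey–Bakshi–Shibata reduction ((S)-Me-CBS, BH3·SMe2) should give the (1R)-alcohol F3. NaH/Et2NCOCl would give the (1R)-N,N-diethylcarbamate F4, and NBS (MeCN, NaHCO3) should brominate the ring position between the side chain and OMe to give the 2-bromoaryl carbamate F5. Bromine–lithium exchange (t-BuLi, THF, −78 °C) with intramolecular attack of the aryllithium on the carbamate carbonyl (Parham-type cyclization) expels diethylamide and closes the lactone to 15 with the C–O stereocentre retained.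

2. Step 5. What may go wrong: loss of kinetic control, either because the long C2″ chain does not fit the confined catalyst pocket (poor facial selectivity at the oxocarbenium ion) or because the product re-ionises and C5″ equilibrates.

   Fallback setting out from 2 and 3 and coming back at 9, under thermodynamic control. Commercial acetone N,N-dimethylhydrazone is lithiated (n-BuLi, THF, 0 °C) and opens 3 to give (2S)-5-(2,2-dimethylhydrazinylidene)hexan-2-ol F6 as its alkoxide. A second lithiation at the remaining methyl group and opening of 2 gives (7S,13S)-10-(2,2-dimethylhydrazinylidene)tetradec-1-ene-7,13-diol F7. Aqueous oxalic acid hydrolyses the hydrazone and closes both rings at once to an equilibrium mixture of 9 and its spiro epimer (2S,5S,7S)-2-(hex-5-en-1-yl)-7-methyl-1,6-dioxaspiro[4.4]nonane F8. The two diastereomers would be separated by chromatography, and F8 re-equilibrated with PPTS and recycled.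

3. Step 4. What may go wrong: premature, uncontrolled proton-catalysed spirocyclization or hydrolysis of the enol ether during desilylation and purification, or palladium-hydride migration of the terminal double bond.

   Fallback setting out from 6 and coming back at 9, replacing the labile enol ether by a base-stable mixed ketal. Gold(I)-catalysed tandem cycloisomerization–hydroalkoxylation of 6 in methanol (Ph3PAuCl/AgOTf cat., PPTS cat., MeOH–CH2Cl2, 0 °C, Et3N quench) would give the cyclic methyl ketal tert-butyl{[(2S)-4-[(5S)-5-(hex-5-en-1-yl)-2-methoxyoxolan-2-yl]butan-2-yl]oxy}dimethylsilane F9. TBAF would give the hydroxy ketal (2S)-4-[(5S)-5-(hex-5-en-1-yl)-2-methoxyoxolan-2-yl]butan-2-ol F10. The chiral Brønsted acid of step 5 would then effect intramolecular transketalization with loss of methanol through the same oxocarbenium ion (catalytic asymmetric transacetalization type) to give 9.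

**Further compounds**

F1 | step 9 | 1-(3,5-dimethoxyphenyl)-7-[(2S,5R,7S)-7-methyl-1,6-dioxaspiro[4.4]nonan-2-yl]heptan-1-ol (both C1 epimers) | COc1cc(OC)cc(c1)C(O)CCCCCC[C@H]1CC[C@@]2(CC[C@H](C)O2)O1
F2 | step 9 | 1-(3,5-dimethoxyphenyl)-7-[(2S,5R,7S)-7-methyl-1,6-dioxaspiro[4.4]nonan-2-yl]heptan-1-one | COc1cc(OC)cc(c1)C(=O)CCCCCC[C@H]1CC[C@@]2(CC[C@H](C)O2)O1
F3 | step 9 | (1R)-1-(3,5-dimethoxyphenyl)-7-[(2S,5R,7S)-7-methyl-1,6-dioxaspiro[4.4]nonan-2-yl]heptan-1-ol | COc1cc(OC)cc(c1)[C@H](O)CCCCCC[C@H]1CC[C@@]2(CC[C@H](C)O2)O1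
F4 | step 9 | (1R)-1-(3,5-dimethoxyphenyl)-7-[(2S,5R,7S)-7-methyl-1,6-dioxaspiro[4.4]nonan-2-yl]heptyl N,N-diethylcarbamate | COc1cc(OC)cc(c1)[C@H](OC(=O)N(CC)CC)CCCCCC[C@H]1CC[C@@]2(CC[C@H](C)O2)O1
F5 | step 9 | (1R)-1-(2-bromo-3,5-dimethoxyphenyl)-7-[(2S,5R,7S)-7-methyl-1,6-dioxaspiro[4.4]nonan-2-yl]heptyl N,N-diethylcarbamate | COc1cc(OC)c(Br)c(c1)[C@H](OC(=O)N(CC)CC)CCCCCC[C@H]1CC[C@@]2(CC[C@H](C)O2)O1
F6 | step 5 | (2S)-5-(2,2-dimethylhydrazinylidene)hexan-2-ol | C[C@H](O)CCC(C)=NN(C)C
F7 | step 5 | (7S,13S)-10-(2,2-dimethylhydrazinylidene)tetradec-1-ene-7,13-diol | C[C@H](O)CCC(=NN(C)C)CC[C@@H](O)CCCCC=C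
F8 | step 5 | (2S,5S,7S)-2-(hex-5-en-1-yl)-7-methyl-1,6-dioxaspiro[4.4]nonane | C=CCCCC[C@H]1CC[C@]2(CC[C@H](C)O2)O1
F9 | step 4 | tert-butyl{[(2S)-4-[(5S)-5-(hex-5-en-1-yl)-2-methoxyoxolan-2-yl]butan-2-yl]oxy}dimethylsilane (both C2 anomers) | C[C@H](O[Si](C)(C)C(C)(C)C)CCC1(OC)CC[C@H](CCCCC=C)O1
F10 | step 4 | (2S)-4-[(5S)-5-(hex-5-en-1-yl)-2-methoxyoxolan-2-yl]butan-2-ol (both C2 anomers) | C[C@H](O)CCC1(OC)CC[C@H](CCCCC=C)O1
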